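**Plan**

- Retrosynthesis: cut the palmitate C–O bond, then trace the primary C–O bond back through a C–Si bond to a C–H bond of a methyl group. Next cut the C5–prenyl bond (to an aryl bromide), the two C–CH3 bonds of the carbinol (to an ester) and the α-C–CH3 bond (to an imide enolate).
- Enabling feature: the acyloxy-bearing CH2 carbon is γ to the tertiary hydroxyl oxygen (O–CMe2–CH(indol-3-yl)–CH2). Silicon placed on that oxygen therefore reaches it through a five-membered 1,2-oxasilolane (O1, Si2, CH2-3, CH-4, CMe2-5).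
- Forward: the chain is built linearly on 5-bromoindole-3-acetic acid (N-silylation, imide, α-methylation, ester, gem-dimethyl carbinol, C5 prenylation). The only ring made is the oxasilolane, closed in step 9 and opened oxidatively in step 10.
- Stereochemistry: the single stereocentre is set in step 3 by Evans methylation under control of (R)-4-benzyl-1,3-oxazolidin-2-one and is not touched afterwards. The descriptor changes from R to S only because CH3 becomes CH2OH in the CIP ranking.
- End game: N-desilylation and primary-selective palmitoylation.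

Key step: step 9

Remark: the target stereocentre is (S); the methyl-bearing intermediates with the same spatial arrangement are (R), and the route is written on that basis.

**Route**

Step 1
Reactants: 1 5-bromoindole-3-acetic acid
Product: 3 2-[5-bromo-1-(triisopropylsilyl)-1H-indol-3-yl]acetic acid, via triisopropylsilyl ester 2 (not isolated)
Conditions: NaH (2.2 equiv), THF/DMF, 0 °C; TIPSCl (2.2 equiv), 0 °C → rt; then K2CO3, MeOH/H2O, 0 °C → rt; aq. citric acid
Reagents that add atoms: triisopropylsilyl chloride, CC(C)[Si](Cl)(C(C)C)C(C)C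
Why: Hydride forms the carboxylate/indolide dianion, both sites are silylated (standard NaH/TIPSCl N-silylation of indoles), and carbonate methanolysis then cleaves the labile silyl ester while the hindered N–Si(i-Pr)3 bond should persist, so nitrogen is masked before any enolate chemistry.

Step 2
Reactants: 3 2-[5-bromo-1-(triisopropylsilyl)-1H-indol-3-yl]acetic acid; 4 (R)-4-benzyl-1,3-oxazolidin-2-one
Product: 6 (R)-4-benzyl-3-{2-[5-bromo-1-(triisopropylsilyl)-1H-indol-3-yl]acetyl}-1,3-oxazolidin-2-one, via mixed pivalic anhydride 5 (not isolated)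
Conditions: PivCl, Et3N, THF, −20 °C; then 4, LiCl, −20 °C → rt
Reagents that add atoms: none
Why: N-Acylation of the oxazolidinone through the mixed pivalic anhydride under Et3N/LiCl activation is the standard mild entry to Evans imides and should leave the N-silylindole and the aryl bromide untouched.

Step 3
Reactants: 6 (R)-4-benzyl-3-{2-[5-bromo-1-(triisopropylsilyl)-1H-indol-3-yl]acetyl}-1,3-oxazolidin-2-one
Product: 8 (R)-4-benzyl-3-{(R)-2-[5-bromo-1-(triisopropylsilyl)-1H-indol-3-yl]propanoyl}-1,3-oxazolidin-2-one, via sodium Z-enolate 7 (not isolated)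
Conditions: NaHMDS (1.1 equiv), THF, −78 °C; MeI (5 equiv), −78 °C
Reagents that add atoms: iodomethane, CI
Why: Evans asymmetric alkylation, in which the chelated sodium (Z)-enolate is methylated on the face opposite the C4 benzyl group of the (R)-auxiliary, which should set the new α-stereocentre as (R) as is established for arylacetyl imides.

Step 4
Reactants: 8 (R)-4-benzyl-3-{(R)-2-[5-bromo-1-(triisopropylsilyl)-1H-indol-3-yl]propanoyl}-1,3-oxazolidin-2-one
Product: 10 (R)-2-[5-bromo-1-(triisopropylsilyl)-1H-indol-3-yl]propanoic acid, via peroxy acid 9 (not isolated)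
Conditions: LiOH·H2O, 30% aq. H2O2, THF/H2O (3:1), 0 °C; aq. Na2SO3; 1 M HCl to pH 3 at 0 °C
Reagents that add atoms: hydrogen peroxide, OO
Why: Hydroperoxide attacks the exocyclic imide carbonyl selectively (standard LiOOH auxiliary cleavage), its low basicity is the established way to release α-arylpropionic acids without epimerisation, and sulfite reduces the intermediate peracid.

Step 5
Reactants: 10 (R)-2-[5-bromo-1-(triisopropylsilyl)-1H-indol-3-yl]propanoic acid
Product: 11 methyl (R)-2-[5-bromo-1-(triisopropylsilyl)-1H-indol-3-yl]propanoate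
Conditions: MeI, KHCO3, DMF, rt
Reagents that add atoms: iodomethane, CI
Why: O-Alkylation of the potassium carboxylate with iodomethane under bicarbonate is too weakly basic to enolise the α-aryl ester, so the stereocentre should be retained.

Step 6
Reactants: 11 methyl (R)-2-[5-bromo-1-(triisopropylsilyl)-1H-indol-3-yl]propanoate
Product: 13 (R)-3-[5-bromo-1-(triisopropylsilyl)-1H-indol-3-yl]-2-methylbutan-2-ol, via methyl ketone 12 (not isolated)
Conditions: MeMgBr (4 equiv), THF, 0 °C → rt; sat. aq. NH4Cl
Reagents that add atoms: methylmagnesium bromide, C[Mg]Br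
Why: Double Grignard addition to the ester through the methyl ketone gives the gem-dimethyl carbinol, and because any enolised ester or ketone stays as its magnesium enolate and cannot go on to the alcohol, the carbinol that forms should keep the configuration of 11 (the classical route from 2-arylpropionates to optically active 3-aryl-2-methylbutan-2-ols).

Step 7
Reactants: 13 (R)-3-[5-bromo-1-(triisopropylsilyl)-1H-indol-3-yl]-2-methylbutan-2-ol; 14 prenyl bromide (1-bromo-3-methylbut-2-ene)
Product: 16 (R)-2-methyl-3-[5-(3-methylbut-2-en-1-yl)-1-(triisopropylsilyl)-1H-indol-3-yl]butan-2-ol, via aryllithium alkoxide 15 (not isolated)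
Conditions: t-BuLi (3.1 equiv), THF, −78 °C; 14 (1.5 equiv), −78 → 0 °C; sat. aq. NH4Cl
Reagents that add atoms: none
Why: One equivalent of tert-butyllithium forms the lithium alkoxide, two more effect bromine–lithium exchange at C5 (standard for 5-bromo-1-silylindoles, C2 being shielded by the N-silyl group), and the aryllithium should be alkylated at the unhindered primary carbon of prenyl bromide (SN2) faster than the hindered tertiary alkoxide.

Step 8
Reactants: 16 (R)-2-methyl-3-[5-(3-methylbut-2-en-1-yl)-1-(triisopropylsilyl)-1H-indol-3-yl]butan-2-ol; 17 diethylsilane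
Product: 18 diethyl{[(R)-2-methyl-3-[5-(3-methylbut-2-en-1-yl)-1-(triisopropylsilyl)-1H-indol-3-yl]butan-2-yl]oxy}silane
Conditions: [Ir(cod)OMe]2 (0.5 mol%), Et2SiH2 (1.5 equiv), THF, rt; volatiles removed in vacuo, filtration through Celite under N2
Reagents that add atoms: none
Why: Iridium-catalysed dehydrogenative O-silylation of alcohols with diethylsilane should stop at the mono-alkoxy hydridosilane for a hindered tertiary alcohol and leave the trisubstituted alkene alone at room temperature.

Step 9
Reactants: 18 diethyl{[(R)-2-methyl-3-[5-(3-methylbut-2-en-1-yl)-1-(triisopropylsilyl)-1H-indol-3-yl]butan-2-yl]oxy}silane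
Product: 19 (R)-2,2-diethyl-5,5-dimethyl-4-[5-(3-methylbut-2-en-1-yl)-1-(triisopropylsilyl)-1H-indol-3-yl]-1,2-oxasilolane
Conditions: [Ir(cod)OMe]2 (1 mol%), 3,4,7,8-tetramethyl-1,10-phenanthroline (2.4 mol%), norbornene (1.2 equiv), THF, 100 °C, sealed tube
Reagents that add atoms: none
Why: The Ir(I)–phenanthroline catalyst inserts into the Si–H bond, norbornene takes up the two hydrogens as norbornane, and the iridium silyl cleaves a C–H bond of the methyl group on the stereocentre (the only primary C–H bond γ to oxygen) to give a six-membered iridacycle from which C–Si reductive elimination releases the product. The closest known reaction type is the iridium-catalysed dehydrogenative γ-C(sp3)–H silylation of diethyl(hydrido)silyl ethers of secondary and tertiary alcohols, of which this is a direct application. The 1,2-oxasilolane (O1–Si2–C3–C4–C5) closes by intramolecular C3–Si bond formation, a five-membered closure helped by the gem-dimethyl group at C5. No stereocentre is created, since silicon carries two ethyl groups and C5 two methyl groups, and C4 keeps its configuration because none of its bonds is broken. The step needs site selectivity: the carbinol methyl groups and the benzylic C–H would have to close a four-membered ring, while indole C2–H (six-membered closure) is buried between the N-triisopropylsilyl group and the branched C3 substituent. The trisubstituted prenyl alkene is a far poorer partner for hydrosilylation or hydrogen transfer than strained norbornene and should therefore survive.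

Step 10
Reactants: 19 (R)-2,2-diethyl-5,5-dimethyl-4-[5-(3-methylbut-2-en-1-yl)-1-(triisopropylsilyl)-1H-indol-3-yl]-1,2-oxasilolane
Product: 20 (S)-3-methyl-2-[5-(3-methylbut-2-en-1-yl)-1-(triisopropylsilyl)-1H-indol-3-yl]butane-1,3-diol
Conditions: 30% aq. H2O2, KHCO3, THF/MeOH (1:1), 50 °C; aq. Na2S2O3
Reagents that add atoms: hydrogen peroxide, OO
Why: Tamao–Fleming oxidation, in which the alkoxy-activated silicon is attacked by hydroperoxide and the CH2 group migrates from silicon to oxygen without touching the adjacent stereocentre, while metal-free bicarbonate-buffered peroxide should spare the trisubstituted alkene and the N-silylated indole.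

Step 11
Reactants: 20 (S)-3-methyl-2-[5-(3-methylbut-2-en-1-yl)-1-(triisopropylsilyl)-1H-indol-3-yl]butane-1,3-diol
Product: 21 (S)-3-methyl-2-[5-(3-methylbut-2-en-1-yl)-1H-indol-3-yl]butane-1,3-diol
Conditions: TBAF (1.2 equiv), THF, 0 °C
Reagents that add atoms: none
Why: Fluoride-induced cleavage of the N–Si bond of N-silylindoles is fast at 0 °C and should leave the diol and the alkene untouched.

Step 12
Reactants: 21 (S)-3-methyl-2-[5-(3-methylbut-2-en-1-yl)-1H-indol-3-yl]butane-1,3-diol; 22 palmitoyl chloride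
Product: 23 (S)-3-hydroxy-3-methyl-2-[5-(3-methylbut-2-en-1-yl)-1H-indol-3-yl]butyl hexadecanoate
Conditions: 22 (1.05 equiv), 2,4,6-collidine, CH2Cl2, −78 → −20 °C
Reagents that add atoms: none
Why: Acylation with an acid chloride and collidine at low temperature is selective for the primary hydroxyl, since the tertiary hydroxyl is too hindered and the indole N–H is not acylated without deprotonation, so the target ester should form directly.

**Compound list**

1 | 2-(5-bromo-1H-indol-3-yl)acetic acid (5-bromoindole-3-acetic acid) | OC(=O)Cc1c[nH]c2ccc(Br)cc12 | starting material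
2 | triisopropylsilyl 2-[5-bromo-1-(triisopropylsilyl)-1H-indol-3-yl]acetate | CC(C)[Si](OC(=O)Cc1cn([Si](C(C)C)(C(C)C)C(C)C)c2ccc(Br)cc12)(C(C)C)C(C)C | intermediate
3 | 2-[5-bromo-1-(triisopropylsilyl)-1H-indol-3-yl]acetic acid | OC(=O)Cc1cn([Si](C(C)C)(C(C)C)C(C)C)c2ccc(Br)cc12 | intermediate
4 | (R)-4-benzyl-1,3-oxazolidin-2-one | O=C1N[C@H](Cc2ccccc2)CO1 | starting material
5 | 2-[5-bromo-1-(triisopropylsilyl)-1H-indol-3-yl]acetic pivalic anhydride | CC(C)(C)C(=O)OC(=O)Cc1cn([Si](C(C)C)(C(C)C)C(C)C)c2ccc(Br)cc12 | intermediate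
6 | (R)-4-benzyl-3-{2-[5-bromo-1-(triisopropylsilyl)-1H-indol-3-yl]acetyl}-1,3-oxazolidin-2-one | O=C(Cc1cn([Si](C(C)C)(C(C)C)C(C)C)c2ccc(Br)cc12)N1[C@H](Cc2ccccc2)COC1=O | intermediate
7 | sodium (Z)-enolate of 6 | [Na+].[O-]/C(=C\c1cn([Si](C(C)C)(C(C)C)C(C)C)c2ccc(Br)cc12)N1[C@H](Cc2ccccc2)COC1=O | intermediate
8 | (R)-4-benzyl-3-{(R)-2-[5-bromo-1-(triisopropylsilyl)-1H-indol-3-yl]propanoyl}-1,3-oxazolidin-2-one | C[C@H](c1cn([Si](C(C)C)(C(C)C)C(C)C)c2ccc(Br)cc12)C(=O)N1[C@H](Cc2ccccc2)COC1=O | intermediate
9 | (R)-2-[5-bromo-1-(triisopropylsilyl)-1H-indol-3-yl]propaneperoxoic acid | C[C@H](c1cn([Si](C(C)C)(C(C)C)C(C)C)c2ccc(Br)cc12)C(=O)OO | intermediate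
10 | (R)-2-[5-bromo-1-(triisopropylsilyl)-1H-indol-3-yl]propanoic acid | C[C@H](c1cn([Si](C(C)C)(C(C)C)C(C)C)c2ccc(Br)cc12)C(O)=O | intermediate
11 | methyl (R)-2-[5-bromo-1-(triisopropylsilyl)-1H-indol-3-yl]propanoate | C[C@H](c1cn([Si](C(C)C)(C(C)C)C(C)C)c2ccc(Br)cc12)C(=O)OC | intermediate
12 | (R)-3-[5-bromo-1-(triisopropylsilyl)-1H-indol-3-yl]butan-2-one | C[C@H](c1cn([Si](C(C)C)(C(C)C)C(C)C)c2ccc(Br)cc12)C(C)=O | intermediate
13 | (R)-3-[5-bromo-1-(triisopropylsilyl)-1H-indol-3-yl]-2-methylbutan-2-ol | C[C@H](c1cn([Si](C(C)C)(C(C)C)C(C)C)c2ccc(Br)cc12)C(C)(C)O | intermediate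
14 | prenyl bromide (1-bromo-3-methylbut-2-ene) | CC(C)=CCBr | starting material
15 | lithium (R)-3-[5-lithio-1-(triisopropylsilyl)-1H-indol-3-yl]-2-methylbutan-2-olate | C[C@H](c1cn([Si](C(C)C)(C(C)C)C(C)C)c2ccc([Li])cc12)C(C)(C)O[Li] | intermediate
16 | (R)-2-methyl-3-[5-(3-methylbut-2-en-1-yl)-1-(triisopropylsilyl)-1H-indol-3-yl]butan-2-ol | C[C@H](c1cn([Si](C(C)C)(C(C)C)C(C)C)c2ccc(CC=C(C)C)cc12)C(C)(C)O | intermediate
17 | diethylsilane | CC[SiH2]CC | starting material
18 | diethyl{[(R)-2-methyl-3-[5-(3-methylbut-2-en-1-yl)-1-(triisopropylsilyl)-1H-indol-3-yl]butan-2-yl]oxy}silane | C[C@H](c1cn([Si](C(C)C)(C(C)C)C(C)C)c2ccc(CC=C(C)C)cc12)C(C)(C)O[SiH](CC)CC | intermediate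
19 | (R)-2,2-diethyl-5,5-dimethyl-4-[5-(3-methylbut-2-en-1-yl)-1-(triisopropylsilyl)-1H-indol-3-yl]-1,2-oxasilolane | CC[Si]1(CC)C[C@H](c2cn([Si](C(C)C)(C(C)C)C(C)C)c3ccc(CC=C(C)C)cc23)C(C)(C)O1 | intermediate
20 | (S)-3-methyl-2-[5-(3-methylbut-2-en-1-yl)-1-(triisopropylsilyl)-1H-indol-3-yl]butane-1,3-diol | OC[C@H](c1cn([Si](C(C)C)(C(C)C)C(C)C)c2ccc(CC=C(C)C)cc12)C(C)(C)O | intermediate
21 | (S)-3-methyl-2-[5-(3-methylbut-2-en-1-yl)-1H-indol-3-yl]butane-1,3-diol | OC[C@H](c1c[nH]c2ccc(CC=C(C)C)cc12)C(C)(C)O | intermediate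
22 | palmitoyl chloride (hexadecanoyl chloride) | CCCCCCCCCCCCCCCC(=O)Cl | starting material
23 | (S)-3-hydroxy-3-methyl-2-[5-(3-methylbut-2-en-1-yl)-1H-indol-3-yl]butyl hexadecanoate (CNP0125367.1) | CCCCCCCCCCCCCCCC(=O)OC[C@H](c1c[nH]c2ccc(CC=C(C)C)cc12)C(C)(C)O | target

**Step count**

Total steps: 12. Longest linear sequence: 12 steps (from 1).

**Steps most likely to fail**

Step 9. The iridium silyl may engage an indole C–H bond in place of the methyl group, may hydrosilylate or isomerise the prenyl alkene, or may fail to cyclise because of crowding around the tertiary silyl ether. The fallback gives up C–H functionalisation and brings in the CH2–O carbon as an electrophile at the imide stage. It sets out from 6 and comes back to the route at 21.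
- The chlorotitanium enolate of 6 (TiCl4, i-Pr2NEt, CH2Cl2, 0 °C) would be hydroxymethylated with s-trioxane/TiCl4 on the face that is methylated in step 3. This should give (R)-4-benzyl-3-{(S)-2-[5-bromo-1-(triisopropylsilyl)-1H-indol-3-yl]-3-hydroxypropanoyl}-1,3-oxazolidin-2-one F1.
- TBSCl/imidazole would give (R)-4-benzyl-3-{(S)-2-[5-bromo-1-(triisopropylsilyl)-1H-indol-3-yl]-3-[(tert-butyldimethylsilyl)oxy]propanoyl}-1,3-oxazolidin-2-one F2.
- LiOH/H2O2 as in step 4 would give (S)-2-[5-bromo-1-(triisopropylsilyl)-1H-indol-3-yl]-3-[(tert-butyldimethylsilyl)oxy]propanoic acid F3.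
- MeI/KHCO3 would give methyl (S)-2-[5-bromo-1-(triisopropylsilyl)-1H-indol-3-yl]-3-[(tert-butyldimethylsilyl)oxy]propanoate F4.
- MeMgBr would give (S)-3-[5-bromo-1-(triisopropylsilyl)-1H-indol-3-yl]-4-[(tert-butyldimethylsilyl)oxy]-2-methylbutan-2-ol F5.
- t-BuLi followed by prenyl bromide as in step 7 would give (S)-4-[(tert-butyldimethylsilyl)oxy]-2-methyl-3-[5-(3-methylbut-2-en-1-yl)-1-(triisopropylsilyl)-1H-indol-3-yl]butan-2-ol F6.
- TBAF (2.5 equiv) would then remove both silyl groups and deliver 21.

Step 10. Oxidation may not stay confined to the C–Si bond: peroxide may epoxidise the prenyl alkene or attack the indole C2–C3 π bond, and the N–Si bond may be partly lost. The fallback changes the order of events so that no alkene is present during the oxidation. It sets out from 13 and comes back at 20.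
- 13 would be O-silylated with diethylsilane as in step 8 to give diethyl{[(R)-3-[5-bromo-1-(triisopropylsilyl)-1H-indol-3-yl]-2-methylbutan-2-yl]oxy}silane F7.
- Cyclisation under the conditions of step 9 would give (R)-4-[5-bromo-1-(triisopropylsilyl)-1H-indol-3-yl]-2,2-diethyl-5,5-dimethyl-1,2-oxasilolane F8.
- Tamao–Fleming oxidation would give (S)-2-[5-bromo-1-(triisopropylsilyl)-1H-indol-3-yl]-3-methylbutane-1,3-diol F9.
- The prenyl group would be attached last by Suzuki–Miyaura coupling with prenylboronic acid pinacol ester under a linear-selective palladium catalyst (bulky NHC or biarylphosphine ligand, aq. K3PO4, THF), which arrives at 20.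

Step 7. The aryllithium may be allylated at the tertiary terminus of prenyl bromide (SN2′, giving the reverse-prenyl isomer), may be quenched by proton transfer, or the alkoxide may be O-prenylated. The fallback replaces organolithium alkylation by cross-coupling. It sets out from 13 and comes back at 16: Suzuki–Miyaura coupling of the free alcohol 13 with prenylboronic acid pinacol ester under the same linear-selective palladium catalysis should give 16 directly. This detour makes no compound outside the list (F0).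

Further compounds
F1 | step 9 | (R)-4-benzyl-3-{(S)-2-[5-bromo-1-(triisopropylsilyl)-1H-indol-3-yl]-3-hydroxypropanoyl}-1,3-oxazolidin-2-one | OC[C@H](c1cn([Si](C(C)C)(C(C)C)C(C)C)c2ccc(Br)cc12)C(=O)N1[C@H](Cc2ccccc2)COC1=O
F2 | step 9 | (R)-4-benzyl-3-{(S)-2-[5-bromo-1-(triisopropylsilyl)-1H-indol-3-yl]-3-[(tert-butyldimethylsilyl)oxy]propanoyl}-1,3-oxazolidin-2-one | CC(C)(C)[Si](C)(C)OC[C@H](c1cn([Si](C(C)C)(C(C)C)C(C)C)c2ccc(Br)cc12)C(=O)N1[C@H](Cc2ccccc2)COC1=O
F3 | step 9 | (S)-2-[5-bromo-1-(triisopropylsilyl)-1H-indol-3-yl]-3-[(tert-butyldimethylsilyl)oxy]propanoic acid | CC(C)(C)[Si](C)(C)OC[C@H](c1cn([Si](C(C)C)(C(C)C)C(C)C)c2ccc(Br)cc12)C(O)=O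
F4 | step 9 | methyl (S)-2-[5-bromo-1-(triisopropylsilyl)-1H-indol-3-yl]-3-[(tert-butyldimethylsilyl)oxy]propanoate | CC(C)(C)[Si](C)(C)OC[C@H](c1cn([Si](C(C)C)(C(C)C)C(C)C)c2ccc(Br)cc12)C(=O)OC
F5 | step 9 | (S)-3-[5-bromo-1-(triisopropylsilyl)-1H-indol-3-yl]-4-[(tert-butyldimethylsilyl)oxy]-2-methylbutan-2-ol | CC(C)(C)[Si](C)(C)OC[C@H](c1cn([Si](C(C)C)(C(C)C)C(C)C)c2ccc(Br)cc12)C(C)(C)O
F6 | step 9 | (S)-4-[(tert-butyldimethylsilyl)oxy]-2-methyl-3-[5-(3-methylbut-2-en-1-yl)-1-(triisopropylsilyl)-1H-indol-3-yl]butan-2-ol | CC(C)(C)[Si](C)(C)OC[C@H](c1cn([Si](C(C)C)(C(C)C)C(C)C)c2ccc(CC=C(C)C)cc12)C(C)(C)O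
F7 | step 10 | diethyl{[(R)-3-[5-bromo-1-(triisopropylsilyl)-1H-indol-3-yl]-2-methylbutan-2-yl]oxy}silane | C[C@H](c1cn([Si](C(C)C)(C(C)C)C(C)C)c2ccc(Br)cc12)C(C)(C)O[SiH](CC)CC
F8 | step 10 | (R)-4-[5-bromo-1-(triisopropylsilyl)-1H-indol-3-yl]-2,2-diethyl-5,5-dimethyl-1,2-oxasilolane | CC[Si]1(CC)C[C@H](c2cn([Si](C(C)C)(C(C)C)C(C)C)c3ccc(Br)cc23)C(C)(C)O1
F9 | step 10 | (S)-2-[5-bromo-1-(triisopropylsilyl)-1H-indol-3-yl]-3-methylbutane-1,3-diol | OC[C@H](c1cn([Si](C(C)C)(C(C)C)C(C)C)c2ccc(Br)cc12)C(C)(C)O
F0 | step 7 | none | none
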